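Numbering: caryophyllane C1–C15 for the terpene half and C1′ for the CH2 between C5 and ring A (the acyl dienone). Ring B is the dihydropyran.
Cuts: ring B at the enol-ether O–C(sp2) bond and at C1′–ring A (giving an acyl trione and a C4-hydroxy C5-carbaldehyde); C8=C13; C1–C11 and C9–C10 together (isobutylene + cyclononenone); C1=C9 (RCM); C8–C9; C5–C6 (epoxide opening).
Enabling feature: the dimethylcyclobutane (C1, C9, C10, C11) is fused to the nine-membered ring directly beside C8. With C8 as a ketone it is therefore the head-to-tail isobutylene adduct of a C1=C9 cyclononenone, and C9, α to that ketone, stays epimerisable.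
Forward order of rings: 1,3-dioxane on C4/C5 (placeholder for ring B), nine-membered ring (RCM), cyclobutane ([2+2]), ring A attached at C1′, ring B closed last.
Stereochemistry: C4 comes from Sharpless epoxidation, C5 from invertive epoxide opening, C1 by relay from C4/C5 in the photocycloaddition, C9 by equilibration to the trans 4/9 fusion, and the side-chain centre from (S)-2-methylbutanoic acid. Any minor terpene enantiomer is shed as a diastereomer after coupling.

Key step: step 9

Assumption: ring A compounds (25–29) are written as the chelated dienol tautomer used in the target SMILES. They are tautomer mixtures in solution, which does not affect the bonds formed.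

Step 1
Reactants: 1 hex-1-en-5-yne
Product: 4 (E)-3-methylhepta-2,6-dien-1-ol, via (E)-dimethyl(2-methylhexa-1,5-dien-1-yl)alane 2 (not isolated), via lithium (E)-butyl(dimethyl)(2-methylhexa-1,5-dien-1-yl)aluminate 3 (not isolated)
Conditions: AlMe3, Cp2ZrCl2 (20 mol %), CH2Cl2, 0 °C to rt; n-BuLi, hexane/THF, −78 to 0 °C; (CH2O)n, rt; aq. work-up
Reagents that add atoms: trimethylaluminium C[Al](C)C; paraformaldehyde (as formaldehyde) C=O
Why: Negishi zirconium-catalysed methylalumination adds Me and Al syn to the terminal alkyne only (the monosubstituted alkene is inert here), and the derived alkenyl aluminate is hydroxymethylated with retention, which fixes the E trisubstituted alkene.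

Step 2
Reactants: 4 (E)-3-methylhepta-2,6-dien-1-ol
Product: 5 [(2S,3S)-3-(but-3-en-1-yl)-3-methyloxiran-2-yl]methanol
Conditions: Ti(OiPr)4 (5 mol %), L-(+)-DET (6 mol %), TBHP, 4 Å MS, CH2Cl2, −20 °C
Reagents that add atoms: tert-butyl hydroperoxide CC(C)(C)OO
Why: Katsuki–Sharpless asymmetric epoxidation is directed by the allylic hydroxyl, so the isolated vinyl group is untouched, and L-(+)-DET should deliver oxygen in the same sense as with geraniol to give the (2S,3S)-epoxide, which sets C4.

Step 3
Reactants: 5 [(2S,3S)-3-(but-3-en-1-yl)-3-methyloxiran-2-yl]methanol; 6 5-bromo-2-methylpent-2-ene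
Product: 8 (2R,3S)-3-methyl-2-(4-methylpent-3-en-1-yl)hept-6-ene-1,3-diol, via (4-methylpent-3-en-1-yl)magnesium bromide 7 (not isolated)
Conditions: 6, Mg, THF; then CuI (15 mol %), 5, THF, −30 to 0 °C; aq. work-up
Reagents that add atoms: none
Why: Copper-catalysed Grignard opening of a 2,3-epoxy alcohol is an SN2 process that avoids the fully substituted epoxide carbon and attacks C2 with inversion, which gives the 1,3-diol, forms C5–C6 and sets C5 so that C3 and C6 end up trans on the later six-membered ring.

Step 4
Reactants: 8 (2R,3S)-3-methyl-2-(4-methylpent-3-en-1-yl)hept-6-ene-1,3-diol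
Product: 9 (4S,5R)-4-(but-3-en-1-yl)-2,2,4-trimethyl-5-(4-methylpent-3-en-1-yl)-1,3-dioxane
Conditions: Me2C(OMe)2, PPTS (cat.), CH2Cl2, rt
Reagents that add atoms: 2,2-dimethoxypropane COC(C)(C)OC
Why: Acid-catalysed transketalisation closes the 1,3-dioxane of the 1,3-diol without touching C4 or C5, and PPTS is too weak to ionise the tertiary alcohol or protonate the alkenes.

Step 5
Reactants: 9 (4S,5R)-4-(but-3-en-1-yl)-2,2,4-trimethyl-5-(4-methylpent-3-en-1-yl)-1,3-dioxane
Product: 11 3-[(4S,5R)-4-(but-3-en-1-yl)-2,2,4-trimethyl-1,3-dioxan-5-yl]propanal, via the secondary ozonide (3,3-dimethyl-1,2,4-trioxolane) of the trisubstituted alkene 10 (not isolated)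
Conditions: O3 (1 equiv, Sudan Red 7B end-point), CH2Cl2, −78 °C; PPh3, −78 °C to rt
Reagents that add atoms: ozone [O-][O+]=O
Why: In this chemoselective ozonolysis the electrophilic ozone consumes the electron-rich trisubstituted alkene well ahead of the monosubstituted one, and PPh3 reduces the ozonide under neutral conditions that spare the acetonide.

Step 6
Reactants: 11 3-[(4S,5R)-4-(but-3-en-1-yl)-2,2,4-trimethyl-1,3-dioxan-5-yl]propanal
Product: 12 5-[(4S,5R)-4-(but-3-en-1-yl)-2,2,4-trimethyl-1,3-dioxan-5-yl]pent-1-en-3-ol (both carbinol epimers)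
Conditions: CH2=CHMgBr, THF, −78 °C
Reagents that add atoms: vinylmagnesium bromide C=C[Mg]Br
Why: Grignard 1,2-addition to an unhindered aldehyde forms C8–C9, and the uncontrolled carbinol centre is erased in the next step.

Step 7
Reactants: 12 5-[(4S,5R)-4-(but-3-en-1-yl)-2,2,4-trimethyl-1,3-dioxan-5-yl]pent-1-en-3-ol
Product: 13 5-[(4S,5R)-4-(but-3-en-1-yl)-2,2,4-trimethyl-1,3-dioxan-5-yl]pent-1-en-3-one
Conditions: DMP, pyridine, CH2Cl2, 0 °C to rt
Reagents that add atoms: none
Why: Dess–Martin oxidation gives the vinyl ketone under buffered, non-nucleophilic conditions that avoid conjugate addition and leave the acetonide and the terminal alkene alone.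

Step 8
Reactants: 13 5-[(4S,5R)-4-(but-3-en-1-yl)-2,2,4-trimethyl-1,3-dioxan-5-yl]pent-1-en-3-one
Product: 14 (Z)-cyclonon-2-enone (C8 ketone, C9=C1 alkene) trans-fused at C4/C5 to the 2,2-dimethyl-1,3-dioxane (C4–O and C5–CH2O, methyl on C4), (4S,5R)
Conditions: Hoveyda–Grubbs II (10 mol %), toluene (1 mM), 80 °C, Ar sparge
Reagents that add atoms: none
Why: In this ring-closing metathesis the catalyst loads at the unhindered butenyl terminus and closes onto the vinyl ketone, the two chains being held gauche on adjacent dioxane carbons, while loss of ethene drives the closure and the less strained Z enone is the expected geometry in a nine-membered ring.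

Step 9
Reactants: 14 (4S,5R,Z)-cyclononenone acetonide; 15 isobutylene
Product: 17 (1R,4S,5R,9S)-8-oxo-13-norcaryophyllane acetonide (11,11-dimethylcyclobutane C1/C9/C10/C11 trans-fused to the nine-membered C8 ketone, H1 and H9 trans, dioxane unchanged), via its cis-fused C9 epimer (1R,4S,5R,9R) 16 (not isolated)
Conditions: 15 (condensed, large excess)/CH2Cl2, hν (366 nm, Pyrex), −70 °C; evaporate; NaOMe (cat.), MeOH, rt
Reagents that add atoms: none
Why: n→π* excitation and intersystem crossing give the twisted triplet enone, which bonds at C9 to the CH2 terminus of isobutylene, and the resulting triplet 1,4-biradical (secondary C1, tertiary C11) undergoes spin inversion and couples C1–C11. This is the enone–alkene [2+2] photocycloaddition long established for cycloalkenones with isobutylene, and the cyclobutane is closed by 1,4-biradical recombination (formal [2+2], a four-membered ring from two π bonds), not in a concerted step. The head-to-tail regiochemistry needed (CMe2 on the β-carbon C1, CH2 on C9) is the normal one for this electron-rich 1,1-dialkylalkene, because the excited enone is polarised Cβ(δ−)/Cα(δ+) and the biradical bonded C9–CH2 closes whereas the one bonded C1–CH2 tends to revert. C1 is set by substrate relay: the trans-fused dioxane pins C3 and C6 and points the C4 methyl (flanked by the syn ketal methyl) over one side of the nine-membered ring, so the sense of enone twist that keeps C2–C3 clear of this methyl should be populated and C11 should bond to C1 anti to it, which is 1R, although this remote control is the untested element of the step. C9 needs no kinetic control, since closure from the twisted enone favours the trans 4/9 fusion and the cis adduct 16 is converted by methoxide through the C8–C9 enolate into the more stable trans-bicyclo[7.2.0]undecanone 17. Z/E isomerisation of the enone is only an energy sink because both geometries return to the same triplet, so trapping is made competitive by near-neat isobutylene at low temperature, and chemoselectivity is secured because the enone is the only chromophore at 366 nm and the product ketone is transparent there.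

Step 10
Reactants: 17 (1R,4S,5R,9S)-8-oxo-13-norcaryophyllane acetonide
Product: 18 (1R,4S,5R,9S)-8-methylene acetonide (17 with C8=C13H2 in place of C8=O)
Conditions: Ph3PCH3Br, KOtBu, THF, 0 to 50 °C
Reagents that add atoms: methyltriphenylphosphonium bromide C[P+](c1ccccc1)(c1ccccc1)c1ccccc1.[Br-]
Why: Wittig methylenation is the standard way to turn 8-oxo-13-norcaryophyllanes into the exocyclic alkene, and the basic medium can only return C9 to its already equilibrated trans configuration.

Step 11
Reactants: 18 (1R,4S,5R,9S)-8-methylene acetonide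
Product: 19 (1R,4S,5R,9S)-5-(hydroxymethyl)-4,5-dihydro-β-caryophyllen-4-ol (tertiary C4–OH, C5–CH2OH, C8 exocyclic methylene)
Conditions: AcOH/THF/H2O (3:1:1), rt
Reagents that add atoms: none
Why: Acid hydrolysis removes an acetonide that is strained by its syn C2/C4 methyl pair and should therefore cleave under conditions too mild to ionise the tertiary C4–OH or protonate the 1,1-disubstituted alkene.

Step 12
Reactants: 19 (1R,4S,5R,9S)-5-(hydroxymethyl)-4,5-dihydro-β-caryophyllen-4-ol
Product: 20 (1R,4S,5S,9S)-4-hydroxy-4,5-dihydro-β-caryophyllene-5-carbaldehyde (C5 unchanged in space; the descriptor changes with CIP priority)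
Conditions: DMP, pyridine, CH2Cl2, 0 °C
Reagents that add atoms: none
Why: Dess–Martin oxidation can only touch the primary alcohol, and the pyridine buffer and low temperature should keep the β-hydroxy aldehyde from retro-aldol cleavage, dehydration and epimerisation at C5.

Step 13
Reactants: 21 (S)-2-methylbutanoic acid; 22 phloroglucinol
Product: 24 (S)-2-methyl-1-(2,4,6-trihydroxyphenyl)butan-1-one, via (S)-2-methylbutanoyl chloride 23 (not isolated)
Conditions: (COCl)2, DMF (cat.), CH2Cl2, rt; then 22, AlCl3, CH2Cl2/PhNO2, 0 °C to rt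
Reagents that add atoms: none
Why: Friedel–Crafts C-acylation of the very electron-rich ring stops at the mono-ketone because the chelated acyl group deactivates it, and the α-stereocentre takes no part in acylium formation and is carried through at or below room temperature.

Step 14
Reactants: 24 (S)-2-methyl-1-(2,4,6-trihydroxyphenyl)butan-1-one
Product: 25 3,5-dihydroxy-6,6-dimethyl-2-[(2S)-2-methylbutanoyl]cyclohexa-2,4-dien-1-one (tautomer of the 2-acyl-4,4-dimethylcyclohexane-1,3,5-trione)
Conditions: MeI (2.1 equiv), NaOMe, MeOH, 0 °C to rt; acidic work-up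
Reagents that add atoms: iodomethane CI
Why: Dearomatising C-methylation of the acylphloroglucinol anion places the second methyl on the already methylated, more nucleophilic carbon to give the gem-dimethyl trione (separated from under- and over-methylated material), and the side-chain centre is safe because the acyl group is locked in the delocalised triketonate.

Step 15
Reactants: 20 (1R,4S,5S,9S)-4-hydroxy-4,5-dihydro-β-caryophyllene-5-carbaldehyde; 25 acyl trione
Product: 27 C1′-alkylated acyl trione (C5–C1′H2 joined to the formerly free ring carbon of 25, C4–OH free, (1R,4S,5R,9S,2″S)), via the C1′ alkylidene trione 26 (not isolated)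
Conditions: L-proline (10 mol %), Hantzsch ester (1.2 equiv), CH2Cl2, rt
Reagents that add atoms: none
Why: In this three-component reductive alkylation (organocatalytic Knoevenagel condensation, then conjugate hydride transfer from the Hantzsch ester) the only free ring CH of 25 condenses with the aldehyde, and the highly electrophilic alkylidene 26 should be reduced faster than a second trione adds, at near-neutral pH that preserves C5 and the β-hydroxyl.

Step 16
Reactants: 27 C1′-alkylated acyl trione
Product: 29 target CNP0591516.1, via the six-membered hemiketal 28 (not isolated)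
Conditions: PPTS (10 mol %), 4 Å MS, toluene, 60 °C
Reagents that add atoms: none
Why: In this acid-catalysed cyclodehydration of a δ-hydroxy vinylogous acid the C4 hydroxyl adds to the unchelated ring carbonyl next to CMe2 and water leaves from the ketal carbon through an oxocarbenium ion, so the C4–O bond and the C4 configuration stay intact while the other ring carbonyl remains locked in the hydrogen-bonded enol with the acyl group.

Compound list
1 | hex-1-en-5-yne | C=CCCC#C | starting material
2 | (E)-dimethyl(2-methylhexa-1,5-dien-1-yl)alane | C=CCC/C(C)=C/[Al](C)C | intermediate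
3 | lithium (E)-butyl(dimethyl)(2-methylhexa-1,5-dien-1-yl)aluminate | [Li+].C=CCC/C(C)=C/[Al-](C)(C)CCCC | intermediate
4 | (E)-3-methylhepta-2,6-dien-1-ol | C=CCC/C(C)=C/CO | intermediate
5 | [(2S,3S)-3-(but-3-en-1-yl)-3-methyloxiran-2-yl]methanol | C=CCC[C@]1(C)O[C@H]1CO | intermediate
6 | 5-bromo-2-methylpent-2-ene | CC(C)=CCCBr | starting material
7 | (4-methylpent-3-en-1-yl)magnesium bromide | CC(C)=CCC[Mg]Br | intermediate
8 | (2R,3S)-3-methyl-2-(4-methylpent-3-en-1-yl)hept-6-ene-1,3-diol | C=CCC[C@](C)(O)[C@@H](CO)CCC=C(C)C | intermediate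
9 | (4S,5R)-4-(but-3-en-1-yl)-2,2,4-trimethyl-5-(4-methylpent-3-en-1-yl)-1,3-dioxane | C=CCC[C@]1(C)OC(C)(C)OC[C@H]1CCC=C(C)C | intermediate
10 | secondary ozonide of the trisubstituted alkene of 9 | C=CCC[C@]1(C)OC(C)(C)OC[C@H]1CCC1OOC(C)(C)O1 | intermediate
11 | 3-[(4S,5R)-4-(but-3-en-1-yl)-2,2,4-trimethyl-1,3-dioxan-5-yl]propanal | C=CCC[C@]1(C)OC(C)(C)OC[C@H]1CCC=O | intermediate
12 | 5-[(4S,5R)-4-(but-3-en-1-yl)-2,2,4-trimethyl-1,3-dioxan-5-yl]pent-1-en-3-ol (carbinol epimers) | C=CCC[C@]1(C)OC(C)(C)OC[C@H]1CCC(O)C=C | intermediate
13 | 5-[(4S,5R)-4-(but-3-en-1-yl)-2,2,4-trimethyl-1,3-dioxan-5-yl]pent-1-en-3-one | C=CCC[C@]1(C)OC(C)(C)OC[C@H]1CCC(=O)C=C | intermediate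
14 | (4S,5R,Z)-cyclonon-2-enone trans-fused to the C4–O/C5–CH2O acetonide | O=C1/C=C\CC[C@]2(C)OC(C)(C)OC[C@H]2CC1 | intermediate
15 | isobutylene | C=C(C)C | starting material
16 | (1R,4S,5R,9R)-8-oxo-13-norcaryophyllane acetonide (cis 4/9 fusion) | O=C1CC[C@@H]2COC(C)(C)O[C@@]2(C)CC[C@@H]2[C@H]1CC2(C)C | intermediate
17 | (1R,4S,5R,9S)-8-oxo-13-norcaryophyllane acetonide (trans 4/9 fusion) | O=C1CC[C@@H]2COC(C)(C)O[C@@]2(C)CC[C@@H]2[C@@H]1CC2(C)C | intermediate
18 | (1R,4S,5R,9S)-8-methylene acetonide | C=C1CC[C@@H]2COC(C)(C)O[C@@]2(C)CC[C@@H]2[C@@H]1CC2(C)C | intermediate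
19 | (1R,4S,5R,9S)-5-(hydroxymethyl)-4,5-dihydro-β-caryophyllen-4-ol | C=C1CC[C@H](CO)[C@@](C)(O)CC[C@@H]2[C@@H]1CC2(C)C | intermediate
20 | (1R,4S,5S,9S)-4-hydroxy-4,5-dihydro-β-caryophyllene-5-carbaldehyde | C=C1CC[C@H](C=O)[C@@](C)(O)CC[C@@H]2[C@@H]1CC2(C)C | intermediate
21 | (S)-2-methylbutanoic acid | CC[C@H](C)C(=O)O | starting material
22 | phloroglucinol | Oc1cc(O)cc(O)c1 | starting material
23 | (S)-2-methylbutanoyl chloride | CC[C@H](C)C(=O)Cl | intermediate
24 | (S)-2-methyl-1-(2,4,6-trihydroxyphenyl)butan-1-one | CC[C@H](C)C(=O)c1c(O)cc(O)cc1O | intermediate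
25 | 3,5-dihydroxy-6,6-dimethyl-2-[(2S)-2-methylbutanoyl]cyclohexa-2,4-dien-1-one | CC[C@H](C)C(=O)C1=C(O)C=C(O)C(C)(C)C1=O | intermediate
26 | C1′ alkylidene trione (Knoevenagel product of 20 and 25) | C=C1CC[C@H](C=C3C(=O)C(C)(C)C(=O)C(C(=O)[C@@H](C)CC)=C3O)[C@@](C)(O)CC[C@@H]2[C@@H]1CC2(C)C | intermediate
27 | C1′-alkylated acyl trione with free C4–OH | C=C1CC[C@H](CC3=C(O)C(C)(C)C(=O)C(C(=O)[C@@H](C)CC)=C3O)[C@@](C)(O)CC[C@@H]2[C@@H]1CC2(C)C | intermediate
28 | six-membered hemiketal of 27 (C4–O on the ring carbon next to CMe2) | C=C1CC[C@@H]2CC3C(O)(O[C@@]2(C)CC[C@@H]2[C@@H]1CC2(C)C)C(C)(C)C(=O)C(C(=O)[C@@H](C)CC)=C3O | intermediate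
29 | CNP0591516.1 | C=C1CC[C@@H]2CC3=C(O[C@@]2(C)CC[C@@H]2[C@@H]1CC2(C)C)C(C)(C)C(=O)C(C(=O)[C@@H](C)CC)=C3O | target

Total steps: 16. Longest linear sequence: 14 (steps 1–12, 15, 16).

Steps most likely to fail

1. Step 9.
- Risk: Z/E isomerisation and radiationless decay of the twisted triplet may outrun trapping by isobutylene. Biradical reversion and disproportionation may erode the conversion. The remote C4/C5 relay may give poor facial selectivity at C1.
- Fallback: the same two bonds are made in two ground-state operations, setting out from 14.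
- Mukaiyama–Michael addition of the tert-butyldimethylsilyl ketene acetal of methyl isobutyrate (cat. TBSNTf2) forms C1–C11 by peripheral attack on the ground-state Z enone. It traps the C8–C9 enolate as the silyl enol ether ester F1.
- DIBAL-H reduces the ester to the neopentyl alcohol F2, and TsCl/pyridine gives the tosylate F3.
- Anhydrous fluoride (TASF) then frees the C9 enolate regiospecifically, and 4-exo-tet alkylation forms C9–C10.
- The same methoxide equilibration brings the material back to the route at 17.

2. Step 8.
- Risk: oligomerisation by cross-metathesis at the butenyl terminus may outrun closure onto the electron-poor, chelating vinyl ketone. Alkene migration before closure may lead to ring contraction.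
- Fallback: the ring is closed one oxidation level lower, setting out from 12.
- Both alkenes of 12 are of the fast-reacting type and its free allylic hydroxyl accelerates metathesis.
- RCM (Grubbs II, CH2Cl2, high dilution) should give the (Z)-cyclonon-2-enol acetonide F4 as a mixture of carbinol epimers.
- Dess–Martin oxidation comes back to the route at 14.

3. Step 15.
- Risk: enamine or enol formation may epimerise C5. Retro-aldol cleavage of C4–C5 or loss of the β-hydroxyl may destroy the aldehyde. Slow condensation of the hindered aldehyde may let a second trione add to the alkylidene.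
- Fallback: the tertiary hydroxyl is masked before the aldehyde is made, setting out from 19.
- TESOTf/2,6-lutidine gives the bis(triethylsilyl) ether F5.
- Swern conditions oxidise the primary silyl ether selectively and directly to the β-silyloxy aldehyde F6, which cannot undergo retro-aldol cleavage.
- The same reductive alkylation with 25 passes through the silylated alkylidene trione F7 to the silyl-protected alkylated trione F8.
- HF·pyridine comes back to the route at 27.

Further compounds
F1 | step 9 | methyl 2-methyl-2-[C1]propanoate on the nine-membered ring with C8(OTBS)=C9 silyl enol ether, acetonide intact, (1R,4S,5R) | COC(=O)C(C)(C)[C@@H]1CC[C@]2(C)OC(C)(C)OC[C@H]2CC/C(O[Si](C)(C)C(C)(C)C)=C\1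
F2 | step 9 | neopentyl alcohol (C10–OH) from reduction of F1 | OCC(C)(C)[C@@H]1CC[C@]2(C)OC(C)(C)OC[C@H]2CC/C(O[Si](C)(C)C(C)(C)C)=C\1
F3 | step 9 | C10 tosylate of F2 | Cc1ccc(cc1)S(=O)(=O)OCC(C)(C)[C@@H]1CC[C@]2(C)OC(C)(C)OC[C@H]2CC/C(O[Si](C)(C)C(C)(C)C)=C\1
F4 | step 8 | (4S,5R,Z)-cyclonon-2-enol acetonide (C8 carbinol epimers) | OC1/C=C\CC[C@]2(C)OC(C)(C)OC[C@H]2CC1
F5 | step 15 | bis(triethylsilyl) ether of 19 | C=C1CC[C@H](CO[Si](CC)(CC)CC)[C@@](C)(O[Si](CC)(CC)CC)CC[C@@H]2[C@@H]1CC2(C)C
F6 | step 15 | 4-(triethylsilyloxy) analogue of aldehyde 20 | C=C1CC[C@H](C=O)[C@@](C)(O[Si](CC)(CC)CC)CC[C@@H]2[C@@H]1CC2(C)C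
F7 | step 15 | 4-(triethylsilyloxy) analogue of alkylidene trione 26 | C=C1CC[C@H](C=C3C(=O)C(C)(C)C(=O)C(C(=O)[C@@H](C)CC)=C3O)[C@@](C)(O[Si](CC)(CC)CC)CC[C@@H]2[C@@H]1CC2(C)C
F8 | step 15 | 4-(triethylsilyloxy) analogue of alkylated trione 27 | C=C1CC[C@H](CC3=C(O)C(C)(C)C(=O)C(C(=O)[C@@H](C)CC)=C3O)[C@@](C)(O[Si](CC)(CC)CC)CC[C@@H]2[C@@H]1CC2(C)C
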